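**Retrosynthetic overview**
1. Target ⇐ site-selective angeloylation of the C-5′ hydroxyl of an anti-1,3-diol ⇐ hydroxyl-directed 1,3-anti reduction of a β-hydroxy enone ⇐ allylic oxidation of the fragment-coupling product.
2. Key disconnection C-2′–C-3′ (alkenyl carbon to carbinol carbon): electrochemical chromium/nickel (Nozaki–Hiyama–Kishi) alkenylation of a lactol by a ring alkenyl triflate.
3. Ring fragment ⇐ (R)-carvone: α′-hydroxylation, Mitsunobu inversion to the cis acetate, Luche reduction, hydroxyl-directed epoxidation, angeloylation, then isopropenyl → methyl ketone → enol triflate.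
4. Side-chain fragment ⇐ D-malic acid: dioxolanone, double MeMgBr addition with lactonisation, reduction to the lactol.
5. Ring order: the carbocycle is bought in carvone; the only ring made is the epoxide (step 4), before the fragments are joined.

Assumption: both five-carbon acyl groups are read from the SMILES as (2Z)-2-methylbut-2-enoates (angelates); (R)-carvone, D-malic acid and angelic acid are taken as commercial.

Locants: ring as 7-oxabicyclo[4.1.0]heptane (C-1 methyl-bearing epoxide carbon, C-2 angelate carbon, C-3 acetate carbon, C-4 side-chain carbon); side chain as hept-1-en-2-yl (C-1′ to C-7′).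

**Route**

Step 1
Reactants: 1 (R)-(−)-carvone
Product: 4 trans-6-hydroxycarvone [(5S,6S)-6-hydroxy-2-methyl-5-(prop-1-en-2-yl)cyclohex-2-en-1-one], via silyl dienol ether 2 (not isolated), via silyloxy ketone 3 (not isolated)
Conditions: LiN(iPr)2, THF, −78 °C; Me3SiCl; then mCPBA, CH2Cl2, −20 °C; then 1 M HCl, THF, 0 °C
Reagents that add atoms: mCPBA, O=C(OO)c1cccc(Cl)c1
Why: Kinetic α′-enolisation followed by Rubottom oxidation; mCPBA epoxidises the electron-rich silyl enol ether on the face away from the C-5 isopropenyl group, so the new hydroxyl is trans to it.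

Step 2
Reactants: 4 trans-6-hydroxycarvone
Product: 5 cis-6-acetoxycarvone [(1R,6S)-3-methyl-2-oxo-6-(prop-1-en-2-yl)cyclohex-3-en-1-yl acetate]
Conditions: AcOH, PPh3, DIAD, toluene, 0 °C → rt
Reagents that add atoms: acetic acid, CC(=O)O
Why: Mitsunobu esterification of an α-hydroxy ketone is an SN2 displacement with clean inversion, turning the trans alcohol into the cis acetate required for the all-cis ring.

Step 3
Reactants: 5 cis-6-acetoxycarvone
Product: 6 all-cis hydroxy acetate [(1R,2S,6S)-2-hydroxy-3-methyl-6-(prop-1-en-2-yl)cyclohex-3-en-1-yl acetate]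
Conditions: NaBH4, CeCl3·7H2O, MeOH, −78 °C; AcOH quench
Reagents that add atoms: none
Why: Luche 1,2-reduction; hydride adds anti to the adjacent acetoxy group (polar Felkin–Anh and axial attack coincide), giving the alcohol cis to both the acetate and the isopropenyl group, and the cold buffered medium prevents acetyl migration.

Step 4
Reactants: 6 all-cis hydroxy acetate
Product: 7 epoxy alcohol [(1R,2R,3R,4S,6S)-2-hydroxy-1-methyl-4-(prop-1-en-2-yl)-7-oxabicyclo[4.1.0]heptan-3-yl acetate]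
Conditions: VO(acac)2 (3 mol %), t-BuOOH, CH2Cl2, 0 °C → rt
Reagents that add atoms: tert-butyl hydroperoxide, CC(C)(C)OO
Why: VO(acac)2-catalysed hydroxyl-directed epoxidation delivers oxygen to the ring alkene on the face of the allylic hydroxyl and leaves the isolated 1,1-disubstituted alkene alone.

Step 5
Reactants: 7 epoxy alcohol
Product: 8 ring angelate [(1S,2R,3R,4S,6S)-3-(acetyloxy)-1-methyl-4-(prop-1-en-2-yl)-7-oxabicyclo[4.1.0]heptan-2-yl (2Z)-2-methylbut-2-enoate]
Conditions: angelic acid, 2,4,6-Cl3C6H2COCl, Et3N, toluene, rt, filter; then 7, 2,6-lutidine, toluene, 70 °C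
Reagents that add atoms: angelic acid, C/C=C(/C)C(=O)O
Why: Yamaguchi-type mixed-anhydride acylation without a nucleophilic catalyst is the usual way to make angelates without Z to E isomerisation, and the weak pyridine base avoids alkoxide-driven acetyl migration; no stereocentre is touched.

Step 6
Reactants: 8 ring angelate
Product: 10 methyl ketone [(1S,2R,3R,4R,6S)-3-(acetyloxy)-4-acetyl-1-methyl-7-oxabicyclo[4.1.0]heptan-2-yl (2Z)-2-methylbut-2-enoate], via ozonide 9 (not isolated)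
Conditions: O3, CH2Cl2, −78 °C (Sudan Red 7B end point); then Me2S, −78 °C → rt
Reagents that add atoms: ozone, [O-][O+]=O
Why: Ozonolysis; the electron-rich 1,1-disubstituted alkene is cleaved much faster than the conjugated angelate, and the dye end point stops the reaction before the enoate reacts.

Step 7
Reactants: 10 methyl ketone
Product: 12 alkenyl triflate [(1S,2R,3R,4R,6S)-3-(acetyloxy)-1-methyl-4-{1-[(trifluoromethanesulfonyl)oxy]ethenyl}-7-oxabicyclo[4.1.0]heptan-2-yl (2Z)-2-methylbut-2-enoate], via potassium enolate 11 (not isolated)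
Conditions: KN(SiMe3)2, THF, −78 °C; then Comins' reagent, −78 °C
Reagents that add atoms: Comins' reagent [N-(5-chloropyridin-2-yl)-1,1,1-trifluoro-N-(trifluoromethanesulfonyl)methanesulfonamide], FC(F)(F)S(=O)(=O)N(c1ccc(Cl)cn1)S(=O)(=O)C(F)(F)F
Why: Kinetic enolate O-triflation; the bulky amide removes a methyl proton rather than the ring methine, and immediate trapping at −78 °C avoids the ring-side enolate that would expel the β-acetate.

Step 8
Reactants: 13 D-(+)-malic acid
Product: 14 dioxolanone acid [2-[(4R)-2,2-dimethyl-5-oxo-1,3-dioxolan-4-yl]acetic acid]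
Conditions: 2,2-dimethoxypropane, TsOH (cat.), rt
Reagents that add atoms: 2,2-dimethoxypropane, COC(C)(C)OC
Why: Acid-catalysed acetalisation engages only the α-hydroxy acid as a five-membered dioxolanone, which differentiates the two carboxyl groups without touching the stereocentre.

Step 9
Reactants: 14 dioxolanone acid
Product: 16 hydroxy lactone [(4R)-4-hydroxy-5,5-dimethyloxolan-2-one], via dihydroxy acid 15 (not isolated)
Conditions: MeMgBr (5 equiv), THF, −78 → 0 °C; then 2 M HCl, rt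
Reagents that add atoms: methylmagnesium bromide, C[Mg]Br
Why: Double Grignard addition takes place at the activated dioxolanone carbonyl while the magnesium carboxylate is inert, and acidification closes the γ-lactone; the malic stereocentre is not involved.

Step 10
Reactants: 16 hydroxy lactone
Product: 17 lactol [(4R)-5,5-dimethyloxolane-2,4-diol, anomer mixture]
Conditions: i-Bu2AlH (2.2 equiv), CH2Cl2, −78 °C; aqueous work-up
Reagents that add atoms: none
Why: Partial reduction of a γ-lactone with i-Bu2AlH at −78 °C stops at the aluminium hemiacetal and gives the lactol.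

Step 11
Reactants: 12 alkenyl triflate; 17 lactol
Product: 18 coupled triol [(1S,2R,3R,4S,6S)-3-(acetyloxy)-1-methyl-4-[(3RS,5R)-3,5,6-trihydroxy-6-methylhept-1-en-2-yl]-7-oxabicyclo[4.1.0]heptan-2-yl (2Z)-2-methylbut-2-enoate]
Conditions: CrCl2 (20 mol %), NiCl2·MeOCH2CH2OMe (3 mol %), Cp2ZrCl2 (2.5 equiv), 4-tert-butylpyridine, LiCl, DMF, rt, undivided cell, Al anode, Ni-foam cathode, constant current (2.5 F/mol); 17 in 2-fold excess
Reagents that add atoms: none
Why: Proposed new method: a CrCl2/NiCl2-electrocatalysed Nozaki–Hiyama–Kishi alkenylation that uses an unprotected γ-lactol as the latent aldehyde: cathodically generated zerovalent nickel inserts into the alkenyl C–OTf bond, the alkenyl group passes to trivalent chromium, and this alkenylchromium adds to the open hydroxy-aldehyde tautomer that the oxophilic Cr and Zr centres draw out of the lactol equilibrium, after which Cp2ZrCl2 frees chromium from the product alkoxide and the cathode returns it to the divalent state, the low potential leaving epoxide, acetate and angelate untouched; the closest known reactions are the electrochemical Nozaki–Hiyama–Kishi coupling of free aldehydes with alkenyl halides or triflates and stoichiometric CrCl2/NiCl2 additions to lactols; C-3′ forms as an epimer mixture that steps 12 and 13 converge.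

Step 12
Reactants: 18 coupled triol
Product: 19 β-hydroxy enone [(1S,2R,3R,4S,6S)-3-(acetyloxy)-4-[(5R)-5,6-dihydroxy-6-methyl-3-oxohept-1-en-2-yl]-1-methyl-7-oxabicyclo[4.1.0]heptan-2-yl (2Z)-2-methylbut-2-enoate]
Conditions: MnO2 (activated, 20 equiv), CH2Cl2, rt; used at once
Reagents that add atoms: none
Why: Allylic oxidation with manganese dioxide (MnO2) oxidises only the allylic secondary alcohol, converging both C-3′ epimers to one enone and leaving the other secondary and the tertiary hydroxyl.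

Step 13
Reactants: 19 β-hydroxy enone
Product: 20 anti-triol [(1S,2R,3R,4S,6S)-3-(acetyloxy)-1-methyl-4-[(3R,5R)-3,5,6-trihydroxy-6-methylhept-1-en-2-yl]-7-oxabicyclo[4.1.0]heptan-2-yl (2Z)-2-methylbut-2-enoate]
Conditions: Me4NBH(OAc)3 (5 equiv), MeCN/AcOH (1:1), −30 °C
Reagents that add atoms: none
Why: Evans–Saksena reduction; boron bound to the C-5′ hydroxyl delivers hydride internally through a chair transition state, giving the 1,3-anti (3′R) alcohol by 1,2-reduction, and the reagent does not reduce esters or the epoxide.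

Step 14
Reactants: 20 anti-triol
Product: 21 target [(1S,2R,3R,4S,6S)-3-(acetyloxy)-4-[(3R,5R)-3,6-dihydroxy-6-methyl-5-{[(2Z)-2-methylbut-2-enoyl]oxy}hept-1-en-2-yl]-1-methyl-7-oxabicyclo[4.1.0]heptan-2-yl (2Z)-2-methylbut-2-enoate]
Conditions: angelic acid, 1-chloro-N,N,2-trimethylprop-1-en-1-amine, CH2Cl2, 0 °C; then 20, Me2SnCl2 (10 mol %), K2CO3, THF, 0 °C → rt
Reagents that add atoms: angelic acid, C/C=C(/C)C(=O)O
Why: Me2SnCl2-catalysed regioselective monoacylation of a 1,2-diol; tin forms a five-membered stannylene only with the vicinal C-5′/C-6′ diol and activates its secondary oxygen, so the isolated allylic C-3′ hydroxyl and the tertiary hydroxyl stay free, and the neutral acid-chloride formation and carbonate base avoid angelate isomerisation.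

**Compound list**

1 | (R)-(−)-carvone, (5R)-2-methyl-5-(prop-1-en-2-yl)cyclohex-2-en-1-one | C=C(C)[C@@H]1CC=C(C)C(=O)C1 | starting material
2 | trimethyl{[(3R)-6-methyl-3-(prop-1-en-2-yl)cyclohexa-1,5-dien-1-yl]oxy}silane (not isolated) | C=C(C)[C@@H]1CC=C(C)C(O[Si](C)(C)C)=C1 | intermediate
3 | (5S,6S)-2-methyl-5-(prop-1-en-2-yl)-6-[(trimethylsilyl)oxy]cyclohex-2-en-1-one (not isolated) | C=C(C)[C@@H]1CC=C(C)C(=O)[C@H]1O[Si](C)(C)C | intermediate
4 | (5S,6S)-6-hydroxy-2-methyl-5-(prop-1-en-2-yl)cyclohex-2-en-1-one (trans) | C=C(C)[C@@H]1CC=C(C)C(=O)[C@H]1O | intermediate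
5 | (1R,6S)-3-methyl-2-oxo-6-(prop-1-en-2-yl)cyclohex-3-en-1-yl acetate (cis) | C=C(C)[C@@H]1CC=C(C)C(=O)[C@@H]1OC(C)=O | intermediate
6 | (1R,2S,6S)-2-hydroxy-3-methyl-6-(prop-1-en-2-yl)cyclohex-3-en-1-yl acetate (all-cis) | C=C(C)[C@@H]1CC=C(C)[C@H](O)[C@@H]1OC(C)=O | intermediate
7 | (1R,2R,3R,4S,6S)-2-hydroxy-1-methyl-4-(prop-1-en-2-yl)-7-oxabicyclo[4.1.0]heptan-3-yl acetate | C=C(C)[C@@H]1C[C@@H]2O[C@]2(C)[C@H](O)[C@@H]1OC(C)=O | intermediate
8 | (1S,2R,3R,4S,6S)-3-(acetyloxy)-1-methyl-4-(prop-1-en-2-yl)-7-oxabicyclo[4.1.0]heptan-2-yl (2Z)-2-methylbut-2-enoate | C=C(C)[C@@H]1C[C@@H]2O[C@]2(C)[C@H](OC(=O)/C(C)=C\C)[C@@H]1OC(C)=O | intermediate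
9 | (1S,2R,3R,4R,6S)-3-(acetyloxy)-1-methyl-4-(3-methyl-1,2,4-trioxolan-3-yl)-7-oxabicyclo[4.1.0]heptan-2-yl (2Z)-2-methylbut-2-enoate, epimers at the trioxolane carbon (not isolated) | CC3(OCOO3)[C@@H]1C[C@@H]2O[C@]2(C)[C@H](OC(=O)/C(C)=C\C)[C@@H]1OC(C)=O | intermediate
10 | (1S,2R,3R,4R,6S)-3-(acetyloxy)-4-acetyl-1-methyl-7-oxabicyclo[4.1.0]heptan-2-yl (2Z)-2-methylbut-2-enoate | CC(=O)[C@@H]1C[C@@H]2O[C@]2(C)[C@H](OC(=O)/C(C)=C\C)[C@@H]1OC(C)=O | intermediate
11 | potassium enolate of 10 on the methyl side (not isolated) | C=C(O[K])[C@@H]1C[C@@H]2O[C@]2(C)[C@H](OC(=O)/C(C)=C\C)[C@@H]1OC(C)=O | intermediate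
12 | (1S,2R,3R,4R,6S)-3-(acetyloxy)-1-methyl-4-{1-[(trifluoromethanesulfonyl)oxy]ethenyl}-7-oxabicyclo[4.1.0]heptan-2-yl (2Z)-2-methylbut-2-enoate | C=C(OS(=O)(=O)C(F)(F)F)[C@@H]1C[C@@H]2O[C@]2(C)[C@H](OC(=O)/C(C)=C\C)[C@@H]1OC(C)=O | intermediate
13 | D-(+)-malic acid, (2R)-2-hydroxybutanedioic acid | OC(=O)C[C@@H](O)C(O)=O | starting material
14 | 2-[(4R)-2,2-dimethyl-5-oxo-1,3-dioxolan-4-yl]acetic acid | OC(=O)C[C@H]1OC(C)(C)OC1=O | intermediate
15 | (3R)-3,4-dihydroxy-4-methylpentanoic acid (not isolated) | OC(=O)C[C@@H](O)C(C)(C)O | intermediate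
16 | (4R)-4-hydroxy-5,5-dimethyloxolan-2-one | O=C1C[C@@H](O)C(C)(C)O1 | intermediate
17 | (4R)-5,5-dimethyloxolane-2,4-diol (anomer mixture) | OC1C[C@@H](O)C(C)(C)O1 | intermediate
18 | (1S,2R,3R,4S,6S)-3-(acetyloxy)-1-methyl-4-[(3RS,5R)-3,5,6-trihydroxy-6-methylhept-1-en-2-yl]-7-oxabicyclo[4.1.0]heptan-2-yl (2Z)-2-methylbut-2-enoate | C=C(C(O)C[C@@H](O)C(C)(C)O)[C@@H]1C[C@@H]2O[C@]2(C)[C@H](OC(=O)/C(C)=C\C)[C@@H]1OC(C)=O | intermediate
19 | (1S,2R,3R,4S,6S)-3-(acetyloxy)-4-[(5R)-5,6-dihydroxy-6-methyl-3-oxohept-1-en-2-yl]-1-methyl-7-oxabicyclo[4.1.0]heptan-2-yl (2Z)-2-methylbut-2-enoate | C=C(C(=O)C[C@@H](O)C(C)(C)O)[C@@H]1C[C@@H]2O[C@]2(C)[C@H](OC(=O)/C(C)=C\C)[C@@H]1OC(C)=O | intermediate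
20 | (1S,2R,3R,4S,6S)-3-(acetyloxy)-1-methyl-4-[(3R,5R)-3,5,6-trihydroxy-6-methylhept-1-en-2-yl]-7-oxabicyclo[4.1.0]heptan-2-yl (2Z)-2-methylbut-2-enoate | C=C([C@H](O)C[C@@H](O)C(C)(C)O)[C@@H]1C[C@@H]2O[C@]2(C)[C@H](OC(=O)/C(C)=C\C)[C@@H]1OC(C)=O | intermediate
21 | (1S,2R,3R,4S,6S)-3-(acetyloxy)-4-[(3R,5R)-3,6-dihydroxy-6-methyl-5-{[(2Z)-2-methylbut-2-enoyl]oxy}hept-1-en-2-yl]-1-methyl-7-oxabicyclo[4.1.0]heptan-2-yl (2Z)-2-methylbut-2-enoate (CNP0105552.1) | C=C([C@H](O)C[C@@H](OC(=O)/C(C)=C\C)C(C)(C)O)[C@@H]1C[C@@H]2O[C@]2(C)[C@H](OC(=O)/C(C)=C\C)[C@@H]1OC(C)=O | target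

**Step count and risks**

Total steps: 14 (ring fragment 7, side-chain fragment 3, union and end-game 4). Longest linear sequence: 11 (steps 1–7, then 11–14).

Steps most likely to fail:

1. Step 11 (the proposed new step): the lactol may open too slowly or its free hydroxyls may stall chromium turnover. Fallback (known chemistry), setting out from lactone 16 and triflate 12: treat 16 with 2,2-dimethoxypropane/MeOH/TsOH to give the open-chain methyl ester acetonide F1, reduce it with i-Bu2AlH at −78 °C to the protected aldehyde F2, and couple F2 with 12 under classical stoichiometric Nozaki–Hiyama–Kishi conditions (CrCl2, NiCl2 cat., DMSO, rt) to the acetonide-protected allylic alcohol F3; 80% aqueous AcOH at 0 °C removes the acetonide and the route is rejoined at 18.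

2. Step 14: the tin catalyst may not discriminate the C-5′/C-6′ diol from the C-3′ hydroxyl well enough. Fallback, setting out from enone 19: acylate its only secondary hydroxyl with the angelic mixed anhydride of step 5 to the bis-angelate enone F4, reduce under Luche conditions (NaBH4, CeCl3·7H2O) to an unselective mixture of 21 and its C-3′ epimer F5, separate by chromatography and return F5 to F4 with MnO2; the route is rejoined at 21.

3. Step 7: any ring-side enolate eliminates the anti-periplanar β-acetate. Fallback, setting out from ketone 10: condense with 1,2-bis(tert-butyldimethylsilyl)hydrazine (Sc(OTf)3 cat.) to the N-silyl hydrazone F6 and treat it with I2 and 1,1,3,3-tetramethylguanidine (Barton vinyl iodide synthesis) to the alkenyl iodide F7, which takes the place of 12 in step 11; the route is rejoined at 18.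

**Further compounds**

F1 | step 11 | methyl 2-[(4R)-2,2,5,5-tetramethyl-1,3-dioxolan-4-yl]acetate | COC(=O)C[C@H]1OC(C)(C)OC1(C)C
F2 | step 11 | 2-[(4R)-2,2,5,5-tetramethyl-1,3-dioxolan-4-yl]acetaldehyde | O=CC[C@H]1OC(C)(C)OC1(C)C
F3 | step 11 | (1S,2R,3R,4S,6S)-3-(acetyloxy)-4-{(3RS)-3-hydroxy-4-[(4R)-2,2,5,5-tetramethyl-1,3-dioxolan-4-yl]but-1-en-2-yl}-1-methyl-7-oxabicyclo[4.1.0]heptan-2-yl (2Z)-2-methylbut-2-enoate | C=C(C(O)C[C@H]3OC(C)(C)OC3(C)C)[C@@H]1C[C@@H]2O[C@]2(C)[C@H](OC(=O)/C(C)=C\C)[C@@H]1OC(C)=O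
F4 | step 14 | (1S,2R,3R,4S,6S)-3-(acetyloxy)-4-[(5R)-6-hydroxy-6-methyl-5-{[(2Z)-2-methylbut-2-enoyl]oxy}-3-oxohept-1-en-2-yl]-1-methyl-7-oxabicyclo[4.1.0]heptan-2-yl (2Z)-2-methylbut-2-enoate | C=C(C(=O)C[C@@H](OC(=O)/C(C)=C\C)C(C)(C)O)[C@@H]1C[C@@H]2O[C@]2(C)[C@H](OC(=O)/C(C)=C\C)[C@@H]1OC(C)=O
F5 | step 14 | (3′S)-epimer of 21, (1S,2R,3R,4S,6S)-3-(acetyloxy)-4-[(3S,5R)-3,6-dihydroxy-6-methyl-5-{[(2Z)-2-methylbut-2-enoyl]oxy}hept-1-en-2-yl]-1-methyl-7-oxabicyclo[4.1.0]heptan-2-yl (2Z)-2-methylbut-2-enoate | C=C([C@@H](O)C[C@@H](OC(=O)/C(C)=C\C)C(C)(C)O)[C@@H]1C[C@@H]2O[C@]2(C)[C@H](OC(=O)/C(C)=C\C)[C@@H]1OC(C)=O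
F6 | step 7 | (1S,2R,3R,4S,6S)-3-(acetyloxy)-4-{1-[2-(tert-butyldimethylsilyl)hydrazinylidene]ethyl}-1-methyl-7-oxabicyclo[4.1.0]heptan-2-yl (2Z)-2-methylbut-2-enoate | CC(=NN[Si](C)(C)C(C)(C)C)[C@@H]1C[C@@H]2O[C@]2(C)[C@H](OC(=O)/C(C)=C\C)[C@@H]1OC(C)=O
F7 | step 7 | (1S,2R,3R,4R,6S)-3-(acetyloxy)-4-(1-iodoethenyl)-1-methyl-7-oxabicyclo[4.1.0]heptan-2-yl (2Z)-2-methylbut-2-enoate | C=C(I)[C@@H]1C[C@@H]2O[C@]2(C)[C@H](OC(=O)/C(C)=C\C)[C@@H]1OC(C)=O
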